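The route rests on disconnecting two aryl–C5 bonds and the pyran O–C bond at once. Ring A C5 (chromene C4a) and ring B C3' each carry an isoprenoid unit ortho to an oxygen (O4, which is pyran O1, and O4') that lies para to a diketone carbonyl, so both are retrons of [3,3] shifts from O-bound tertiary ethers. One heating of a dibenzoylmethane bearing a 1,1-dimethylpropargyl ether on O4, a 1,1-dimethylallyl ether on O4' and a MOM ether on O2 should install the prenyl group and, via an allenylphenol and oxa-6π closure, the 2H-pyran fused at C4–C5 of ring A. The precursor arises by crossed Claisen condensation of two simple aryl fragments.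

Key step: step 6

Remark on the chemistry: the target has no stereocentre and no configurable double bond (the prenyl terminus carries two methyl groups, the chromene alkene is cis by ring constraint). It is achiral, so no stereocontrol is required.

Step 1
Reactants: 1 2,4-dihydroxyacetophenone; 2 3-chloro-3-methylbut-1-yne
Product: 3 1-[2-hydroxy-4-(2-methylbut-3-yn-2-yloxy)phenyl]ethanone
Conditions: CuCl2·2H2O (1 mol%), DBU (1.2 equiv), MeCN, 0 °C → rt
Reagents that add atoms: none
Why: Copper-catalysed propargylic O-alkylation (substitution through a copper acetylide/allenylidene) should take the free, more acidic 4-OH, since the 2-OH is locked in a hydrogen bond to the acetyl carbonyl and is far less nucleophilic.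

Step 2
Reactants: 3 1-[2-hydroxy-4-(2-methylbut-3-yn-2-yloxy)phenyl]ethanone
Product: 4 1-[2-(methoxymethoxy)-4-(2-methylbut-3-yn-2-yloxy)phenyl]ethanone
Conditions: MOMCl (1.5 equiv), i-Pr2NEt (2 equiv), CH2Cl2, 0 °C → 40 °C
Reagents that add atoms: chloromethyl methyl ether (MOMCl), COCCl
Why: Williamson-type etherification of the chelated phenol under amine base should proceed on gentle warming without touching the ketone or the terminal alkyne, and the MOM group later breaks the chelate, tolerates strong base and heat, and blocks flavone closure.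

Step 3
Reactants: 5 methyl 4-hydroxybenzoate; 2 3-chloro-3-methylbut-1-yne
Product: 6 methyl 4-(2-methylbut-3-yn-2-yloxy)benzoate
Conditions: CuCl2·2H2O (1 mol%), DBU (1.2 equiv), MeCN, 0 °C → rt
Reagents that add atoms: none
Why: The same copper-catalysed propargylic O-alkylation works well on electron-poor phenols, and the methyl ester is inert to DBU in cold acetonitrile.

Step 4
Reactants: 6 methyl 4-(2-methylbut-3-yn-2-yloxy)benzoate
Product: 7 methyl 4-(2-methylbut-3-en-2-yloxy)benzoate
Conditions: H2 (1 atm), Lindlar catalyst (Pd/CaCO3, Pb-poisoned), quinoline, EtOAc, rt, stopped after 1 equiv H2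
Reagents that add atoms: none
Why: Lindlar semihydrogenation should stop at the vinyl group because the poisoned palladium reduces the terminal alkyne much faster than the monosubstituted alkene and should not hydrogenolyse the tertiary allylic C–O bond at 1 atm.

Step 5
Reactants: 4 1-[2-(methoxymethoxy)-4-(2-methylbut-3-yn-2-yloxy)phenyl]ethanone; 7 methyl 4-(2-methylbut-3-en-2-yloxy)benzoate
Product: 8 1-[2-(methoxymethoxy)-4-(2-methylbut-3-yn-2-yloxy)phenyl]-3-[4-(2-methylbut-3-en-2-yloxy)phenyl]propane-1,3-dione
Conditions: LiHMDS (3 equiv), THF, −78 °C → rt; AcOH quench at 0 °C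
Reagents that add atoms: none
Why: Crossed Claisen condensation: only ketone 4 is enolisable, ester 7 has no α-hydrogen, the hindered amide base deprotonates the methyl ketone in preference to the less acidic terminal alkyne, and irreversible formation of the diketonate drives the acylation at a temperature at which neither tertiary ether rearranges.

Step 6
Reactants: 8 1-[2-(methoxymethoxy)-4-(2-methylbut-3-yn-2-yloxy)phenyl]-3-[4-(2-methylbut-3-en-2-yloxy)phenyl]propane-1,3-dione
Product: 12 1-[4-hydroxy-3-(3-methylbut-2-enyl)phenyl]-3-[7-(methoxymethoxy)-2,2-dimethyl-2H-chromen-6-yl]propane-1,3-dione, via 1-[4-hydroxy-3-(3-methylbut-2-enyl)phenyl]-3-[2-(methoxymethoxy)-4-(2-methylbut-3-yn-2-yloxy)phenyl]propane-1,3-dione 9 (not isolated), via 1-[4-hydroxy-2-(methoxymethoxy)-5-(3-methylbuta-1,2-dienyl)phenyl]-3-[4-hydroxy-3-(3-methylbut-2-enyl)phenyl]propane-1,3-dione 10 (not isolated), via 1-[4-hydroxy-3-(3-methylbut-2-enyl)phenyl]-3-[(3Z)-6-(methoxymethoxy)-3-(3-methylbut-2-enylidene)-4-oxocyclohexa-1,5-dien-1-yl]propane-1,3-dione 11 (not isolated)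
Conditions: PhNEt2 (degassed), Ar, sealed tube, 140 °C then 190 °C
Reagents that add atoms: none
Why: On heating, the ring B aryl 1,1-dimethylallyl ether should undergo a chair aromatic Claisen [3,3] shift to one of its two equivalent ortho carbons and rearomatise to the ortho-prenylphenol 9 (new C3'–CH2 bond). At the higher temperature the ring A aryl 1,1-dimethylpropargyl ether should shift [3,3] to C5 (new C5–chromene C4 bond) and rearomatise to the allenylphenol 10, which passes by a [1,5] hydrogen shift to the vinyl ortho-quinone methide 11. The six-membered 2H-pyran, the only ring formed, then closes by a thermal disrotatory oxa-6π electrocyclisation in which O4 bonds to the dimethyl-bearing carbon. The closest known reaction types are the thermal conversion of aryl 1,1-dimethylpropargyl ethers into 2,2-dimethyl-2H-chromenes and the aromatic Claisen rearrangement of aryl 1,1-dimethylallyl ethers into ortho-prenylphenols, both run in hot N,N-diethylaniline on para-acyl aryl ethers. No stereocentre is formed; the selectivity needed is C5 over C3 on ring A, which the MOM ether on O2 should secure by removing the hydroxyl-to-ketone chelate whose bond fixation steers such ethers to C3, by making C5 the position para to an alkoxy donor, and by crowding C3 between two oxygen substituents, as in the classical switch seen for O2-alkylated 4-O-allyl resacetophenones, while ring B has equivalent ortho sites. Both events are reagent-free isomerisations insulated from each other by the diketone spacer, and the basic solvent should hold back ionisation with loss of isoprene and acid-driven chroman formation, flavone closure being blocked by the MOM group.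

Step 7
Reactants: 12 1-[4-hydroxy-3-(3-methylbut-2-enyl)phenyl]-3-[7-(methoxymethoxy)-2,2-dimethyl-2H-chromen-6-yl]propane-1,3-dione
Product: 13 glyinflanin C, 1-[4-hydroxy-3-(3-methylbut-2-enyl)phenyl]-3-(7-hydroxy-2,2-dimethyl-2H-chromen-6-yl)propane-1,3-dione
Conditions: HCl (ca. 1 M) in MeOH, 0 °C → rt, short; NaHCO3 quench
Reagents that add atoms: none
Why: Acid-catalysed acetal exchange (MOM cleavage) should be fast for an ortho-acyl aryl MOM ether, whose chelated phenol is a good leaving group, so cool, short exposure should spare the prenyl and chromene alkenes and avoid cyclodehydration to the flavone.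

Compound list
1 | 2,4-dihydroxyacetophenone | CC(=O)c1ccc(O)cc1O | starting material
2 | 3-chloro-3-methylbut-1-yne | CC(C)(Cl)C#C | starting material
3 | 1-[2-hydroxy-4-(2-methylbut-3-yn-2-yloxy)phenyl]ethanone | CC(=O)c1ccc(OC(C)(C)C#C)cc1O | intermediate
4 | 1-[2-(methoxymethoxy)-4-(2-methylbut-3-yn-2-yloxy)phenyl]ethanone | CC(=O)c1ccc(OC(C)(C)C#C)cc1OCOC | intermediate
5 | methyl 4-hydroxybenzoate | COC(=O)c1ccc(O)cc1 | starting material
6 | methyl 4-(2-methylbut-3-yn-2-yloxy)benzoate | COC(=O)c1ccc(OC(C)(C)C#C)cc1 | intermediate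
7 | methyl 4-(2-methylbut-3-en-2-yloxy)benzoate | COC(=O)c1ccc(OC(C)(C)C=C)cc1 | intermediate
8 | 1-[2-(methoxymethoxy)-4-(2-methylbut-3-yn-2-yloxy)phenyl]-3-[4-(2-methylbut-3-en-2-yloxy)phenyl]propane-1,3-dione | C=CC(C)(C)Oc1ccc(cc1)C(=O)CC(=O)c1ccc(OC(C)(C)C#C)cc1OCOC | intermediate
9 | 1-[4-hydroxy-3-(3-methylbut-2-enyl)phenyl]-3-[2-(methoxymethoxy)-4-(2-methylbut-3-yn-2-yloxy)phenyl]propane-1,3-dione | CC(C)=CCc1cc(ccc1O)C(=O)CC(=O)c1ccc(OC(C)(C)C#C)cc1OCOC | intermediate
10 | 1-[4-hydroxy-2-(methoxymethoxy)-5-(3-methylbuta-1,2-dienyl)phenyl]-3-[4-hydroxy-3-(3-methylbut-2-enyl)phenyl]propane-1,3-dione | CC(C)=CCc1cc(ccc1O)C(=O)CC(=O)c1cc(C=C=C(C)C)c(O)cc1OCOC | intermediate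
11 | 1-[4-hydroxy-3-(3-methylbut-2-enyl)phenyl]-3-[(3Z)-6-(methoxymethoxy)-3-(3-methylbut-2-enylidene)-4-oxocyclohexa-1,5-dien-1-yl]propane-1,3-dione | CC(C)=C/C=C1/C=C(C(=O)CC(=O)c2ccc(O)c(CC=C(C)C)c2)C(OCOC)=CC1=O | intermediate
12 | 1-[4-hydroxy-3-(3-methylbut-2-enyl)phenyl]-3-[7-(methoxymethoxy)-2,2-dimethyl-2H-chromen-6-yl]propane-1,3-dione | CC(C)=CCc1cc(C(=O)CC(=O)c2cc3c(cc2OCOC)OC(C)(C)C=C3)ccc1O | intermediate
13 | glyinflanin C, 1-[4-hydroxy-3-(3-methylbut-2-enyl)phenyl]-3-(7-hydroxy-2,2-dimethyl-2H-chromen-6-yl)propane-1,3-dione | CC(C)=CCc1cc(C(=O)CC(=O)c2cc3c(cc2O)OC(C)(C)C=C3)ccc1O | target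

Total step count: 7. Longest linear sequence: 5 steps (steps 1, 2, 5, 6, 7 from 1; equally steps 3, 4, 5, 6, 7 from 5).

Steps most likely to fail

Step 6. The [3,3] shift of the ring A propargyl ether may run towards C3 and give the angular pyran. The tertiary allyl ether on ring B may ionise with loss of isoprene, or the diketone may decay during the heating. Fallback, setting out from 7 and 4 and returning at 13: the two rearrangements would be run separately on the fragments before they are joined, each at its own temperature, with isomers removed on small, simple compounds. Heating 7 in N,N-diethylaniline at about 150 °C should give methyl 4-hydroxy-3-(3-methylbut-2-enyl)benzoate F1, which MOMCl and i-Pr2NEt would convert into methyl 4-(methoxymethoxy)-3-(3-methylbut-2-enyl)benzoate F2. Heating 4 in N,N-diethylaniline at about 190 °C should give 1-[7-(methoxymethoxy)-2,2-dimethyl-2H-chromen-6-yl]ethanone F3, the substrate class closest to the classical C5 switch, freed of any angular isomer by chromatography. LiHMDS-mediated Claisen condensation of F3 with F2 should give 1-[4-(methoxymethoxy)-3-(3-methylbut-2-enyl)phenyl]-3-[7-(methoxymethoxy)-2,2-dimethyl-2H-chromen-6-yl]propane-1,3-dione F4. Methanolic HCl at room temperature would then remove both MOM groups and give 13.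

Step 5. Acylation of the ketone enolate by the electron-rich methyl ester may be slow, so that enolate self-condensation or metalation of the terminal alkyne by the excess base takes over. Fallback, setting out from 7 and 4 and returning at 8: an aldol addition followed by oxidation, which needs one equivalent of base and a far more electrophilic partner. DIBAL-H reduction of 7 (CH2Cl2, −78 °C) should give [4-(2-methylbut-3-en-2-yloxy)phenyl]methanol F5, and MnO2 would oxidise it to 4-(2-methylbut-3-en-2-yloxy)benzaldehyde F6. Addition of the lithium enolate of 4 (LDA, 1.05 equiv, THF, −78 °C) should give racemic 3-hydroxy-1-[2-(methoxymethoxy)-4-(2-methylbut-3-yn-2-yloxy)phenyl]-3-[4-(2-methylbut-3-en-2-yloxy)phenyl]propan-1-one F7. Dess–Martin periodinane (NaHCO3, CH2Cl2) would oxidise F7 to diketone 8, erasing its stereocentre.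

Step 7. Acid may trigger side reactions during the acetal cleavage: cyclodehydration of the freed ortho-hydroxy diketone to a flavone, closure of the ortho-prenylphenol onto its alkene, or addition to the chromene double bond. Fallback, setting out from 3 and returning at 13: an O2 acetal that is removed by fluoride instead of acid. Compound 3 would be treated with SEMCl and i-Pr2NEt to give 1-[4-(2-methylbut-3-yn-2-yloxy)-2-{[2-(trimethylsilyl)ethoxy]methoxy}phenyl]ethanone F8. Condensation with 7 as in step 5 should give 1-[4-(2-methylbut-3-yn-2-yloxy)-2-{[2-(trimethylsilyl)ethoxy]methoxy}phenyl]-3-[4-(2-methylbut-3-en-2-yloxy)phenyl]propane-1,3-dione F9. Heating as in step 6 should give 1-[4-hydroxy-3-(3-methylbut-2-enyl)phenyl]-3-(2,2-dimethyl-7-{[2-(trimethylsilyl)ethoxy]methoxy}-2H-chromen-6-yl)propane-1,3-dione F10, the alkoxymethyl ether exerting the same regiocontrol as MOM. TBAF in THF/DMPU at 40–60 °C would then release 13 by fluoride-induced fragmentation under non-acidic conditions.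

Further compounds
F1 | step 6 | methyl 4-hydroxy-3-(3-methylbut-2-enyl)benzoate | COC(=O)c1ccc(O)c(CC=C(C)C)c1
F2 | step 6 | methyl 4-(methoxymethoxy)-3-(3-methylbut-2-enyl)benzoate | COCOc1ccc(cc1CC=C(C)C)C(=O)OC
F3 | step 6 | 1-[7-(methoxymethoxy)-2,2-dimethyl-2H-chromen-6-yl]ethanone | CC(=O)c1cc2C=CC(C)(C)Oc2cc1OCOC
F4 | step 6 | 1-[4-(methoxymethoxy)-3-(3-methylbut-2-enyl)phenyl]-3-[7-(methoxymethoxy)-2,2-dimethyl-2H-chromen-6-yl]propane-1,3-dione | CC(C)=CCc1cc(ccc1OCOC)C(=O)CC(=O)c1cc2C=CC(C)(C)Oc2cc1OCOC
F5 | step 5 | [4-(2-methylbut-3-en-2-yloxy)phenyl]methanol | C=CC(C)(C)Oc1ccc(CO)cc1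
F6 | step 5 | 4-(2-methylbut-3-en-2-yloxy)benzaldehyde | C=CC(C)(C)Oc1ccc(C=O)cc1
F7 | step 5 | racemic 3-hydroxy-1-[2-(methoxymethoxy)-4-(2-methylbut-3-yn-2-yloxy)phenyl]-3-[4-(2-methylbut-3-en-2-yloxy)phenyl]propan-1-one | C=CC(C)(C)Oc1ccc(cc1)C(O)CC(=O)c1ccc(OC(C)(C)C#C)cc1OCOC
F8 | step 7 | 1-[4-(2-methylbut-3-yn-2-yloxy)-2-{[2-(trimethylsilyl)ethoxy]methoxy}phenyl]ethanone | CC(=O)c1ccc(OC(C)(C)C#C)cc1OCOCC[Si](C)(C)C
F9 | step 7 | 1-[4-(2-methylbut-3-yn-2-yloxy)-2-{[2-(trimethylsilyl)ethoxy]methoxy}phenyl]-3-[4-(2-methylbut-3-en-2-yloxy)phenyl]propane-1,3-dione | C=CC(C)(C)Oc1ccc(cc1)C(=O)CC(=O)c1ccc(OC(C)(C)C#C)cc1OCOCC[Si](C)(C)C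
F10 | step 7 | 1-[4-hydroxy-3-(3-methylbut-2-enyl)phenyl]-3-(2,2-dimethyl-7-{[2-(trimethylsilyl)ethoxy]methoxy}-2H-chromen-6-yl)propane-1,3-dione | CC(C)=CCc1cc(C(=O)CC(=O)c2cc3c(cc2OCOCC[Si](C)(C)C)OC(C)(C)C=C3)ccc1O
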